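**Retrosynthetic overview**
- The plan rests on central ring B (butyryl on C1): C3 and C5 each lie between two oxygen-bearing carbons (C2/C4 and C4/C6), so both can be aryllithium sites, and each bridging CH2 is traced back to the formyl carbon of a terminal ring (rings A and C are identical).
- Last disconnection: the three aryl–C(=O) bonds, each at the only unsubstituted carbon of its ring (threefold Friedel–Crafts butyrylation).
- Key disconnection: the two ring B C3/C5–CH bonds, made by adding a ring B dilithio species to two molecules of a ring A/C aldehyde; one hydrogenolysis then removes the carbinol oxygens and all benzyl groups.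
- No ring is formed; ring B comes from phloroglucinol, and rings A and C come from 2-methylphloroglucinol.

Key step: step 6

Remark: the target is achiral; the two carbinol centres of 12 form without control (meso and racemic diastereomers) and are carried as a mixture because both become CH2 in step 7.

**Route**

Step 1
Reactants: 1 phloroglucinol
Product: 2 phloroglucinol triacetate (benzene-1,3,5-triyl triacetate)
Conditions: Ac2O, pyridine, DMAP (cat.), 0 °C → rt
Reagents that add atoms: acetic anhydride CC(=O)OC(C)=O
Why: Threefold O-acetylation of a phenol (nucleophilic acyl substitution) is routine and gives the masked phenol needed for clean O-benzylation in step 2.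

Step 2
Reactants: 2 phloroglucinol triacetate; 3 benzyl bromide
Product: 4 1,3,5-tris(benzyloxy)benzene
Conditions: NaH (7 equiv.), BnBr (3.6 equiv.), DMF, 0 °C; H2O (3 equiv.) added slowly; → rt
Reagents that add atoms: benzyl bromide BrCc1ccccc1
Why: Hydroxide formed in the flask removes the acetates one at a time, so each phenoxide is released at low concentration in excess benzyl bromide and undergoes Williamson O-benzylation instead of the C-benzylation typical of free phloroglucinol.

Step 3
Reactants: 4 1,3,5-tris(benzyloxy)benzene
Product: 5 1,3,5-tris(benzyloxy)-2,4-dibromobenzene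
Conditions: NBS (2.05 equiv.), CH2Cl2–MeCN, 0 °C → rt, dark
Reagents that add atoms: N-bromosuccinimide O=C1CCC(=O)N1Br
Why: Electrophilic aromatic bromination of a trialkoxybenzene whose three open positions are equivalent should stop at the single possible dibromide, because each bromine deactivates the ring and the stoichiometry is limited to two equivalents.

Step 4
Reactants: 6 2-methylphloroglucinol
Product: 8 2,4,6-trihydroxy-3-methylbenzaldehyde, via iminium chloride 7 (not isolated)
Conditions: POCl3 (1.1 equiv.), DMF, EtOAc, 0 °C → rt; then H2O, 60 °C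
Reagents that add atoms: N,N-dimethylformamide CN(C)C=O; water O
Why: Vilsmeier–Haack formylation at one of the two symmetry-equivalent open positions gives iminium salt 7, which deactivates the ring against a second formylation and is hydrolysed to the aldehyde.

Step 5
Reactants: 8 2,4,6-trihydroxy-3-methylbenzaldehyde; 3 benzyl bromide
Product: 9 2,4,6-tris(benzyloxy)-3-methylbenzaldehyde
Conditions: BnBr (3.6 equiv.), K2CO3 (4.5 equiv.), DMF, 60 °C
Reagents that add atoms: benzyl bromide BrCc1ccccc1
Why: Williamson ether synthesis should be O-selective here because the formyl group lowers the carbon nucleophilicity of the ring, so the remaining C5–H is not benzylated.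

Step 6
Reactants: 5 1,3,5-tris(benzyloxy)-2,4-dibromobenzene; 9 2,4,6-tris(benzyloxy)-3-methylbenzaldehyde (2.2 equiv.)
Product: 12 nonabenzyl bis(diarylcarbinol) [2,4,6-tris(benzyloxy)-1,3-phenylene]bis{[2,4,6-tris(benzyloxy)-3-methylphenyl]methanol} as a diastereomer mixture, via dilithioarene 10 (not isolated), via dilithium dialkoxide 11 (not isolated)
Conditions: t-BuLi (4.2 equiv.), THF, −78 °C; then 9 in THF, −78 → 0 °C; sat. aq. NH4Cl
Reagents that add atoms: none
Why: Both bromines of 5 undergo bromine–lithium exchange with t-BuLi (the second equivalent per bromine destroys t-BuBr) to give dilithioarene 10, whose two C–Li carbons are each held between two benzyloxy oxygens and add to the non-enolisable formyl groups of two molecules of 9 to give dialkoxide 11, protonated to 12 on work-up. The closest known reaction type is halogen–lithium exchange on 2,6-dialkoxyaryl bromides followed by 1,2-addition to 2,6-dialkoxybenzaldehydes, including twofold exchange on dibromo-polyalkoxybenzenes. No ring closes; the step forms the two ring B C(aryl)–CH(OH) bonds intermolecularly. The two carbinol centres are not controlled and need not be, since both are reduced to CH2 in step 7. The step needs the correct constitution and exchange in preference to benzylic deprotonation or Wittig rearrangement of the benzyl ethers; the first is fixed by the bromine positions in 5 and the second by the speed of the exchange at −78 °C. Both partners carry no ketone because a butyryl group would be enolised or attacked by 10, which is why acylation is left to step 8.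

Step 7
Reactants: 12 nonabenzyl bis(diarylcarbinol)
Product: 13 2,4-bis[(2,4,6-trihydroxy-3-methylphenyl)methyl]benzene-1,3,5-triol
Conditions: H2 (1–3 atm), 10% Pd/C, THF–MeOH (degassed), AcOH (cat.), rt; product handled under argon and used directly
Reagents that add atoms: none
Why: Catalytic hydrogenolysis cleaves the nine O-benzyl groups, and the unveiled ortho- and para-hydroxyls let each doubly benzylic carbinol lose water to a quinone methide that is hydrogenated to the CH2 bridge.

Step 8
Reactants: 13 2,4-bis[(2,4,6-trihydroxy-3-methylphenyl)methyl]benzene-1,3,5-triol; 14 butyryl chloride (3.3 equiv.)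
Product: 15 target, 1-[3,5-bis[(3-butanoyl-2,4,6-trihydroxy-5-methylphenyl)methyl]-2,4,6-trihydroxyphenyl]butan-1-one
Conditions: butyryl chloride, AlCl3 (excess), PhNO2–CH2Cl2, 0 → 45 °C; then ice, aq. HCl
Reagents that add atoms: butyryl chloride CCCC(Cl)=O
Why: Friedel–Crafts acylation of a phloroglucinol should go at the single open carbon of each ring, which lies between two hydroxyls, with any O-butyrate moved to carbon by Fries rearrangement under AlCl3 and each ring limited to one acyl group.

**Compound list**
1 | phloroglucinol | Oc1cc(O)cc(O)c1 | starting material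
2 | phloroglucinol triacetate | CC(=O)Oc1cc(OC(C)=O)cc(OC(C)=O)c1 | intermediate
3 | benzyl bromide | BrCc1ccccc1 | starting material
4 | 1,3,5-tris(benzyloxy)benzene | c1ccc(COc2cc(OCc3ccccc3)cc(OCc3ccccc3)c2)cc1 | intermediate
5 | 1,3,5-tris(benzyloxy)-2,4-dibromobenzene | Brc1c(OCc2ccccc2)cc(OCc2ccccc2)c(Br)c1OCc1ccccc1 | intermediate
6 | 2-methylphloroglucinol | Cc1c(O)cc(O)cc1O | starting material
7 | N,N-dimethyl-(2,4,6-trihydroxy-3-methylphenyl)methaniminium chloride (not isolated) | C[N+](C)=Cc1c(O)c(C)c(O)cc1O.[Cl-] | intermediate
8 | 2,4,6-trihydroxy-3-methylbenzaldehyde | O=Cc1c(O)c(C)c(O)cc1O | intermediate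
9 | 2,4,6-tris(benzyloxy)-3-methylbenzaldehyde | O=Cc1c(OCc2ccccc2)c(C)c(OCc2ccccc2)cc1OCc1ccccc1 | intermediate
10 | 2,4,6-tris(benzyloxy)-1,3-dilithiobenzene (not isolated) | [Li]c1c(OCc2ccccc2)cc(OCc2ccccc2)c([Li])c1OCc1ccccc1 | intermediate
11 | dilithium dialkoxide of 12 (not isolated) | Cc1c(OCc2ccccc2)cc(OCc2ccccc2)c(C(O[Li])c2c(OCc3ccccc3)cc(OCc3ccccc3)c(C(O[Li])c3c(OCc4ccccc4)cc(OCc4ccccc4)c(C)c3OCc3ccccc3)c2OCc2ccccc2)c1OCc1ccccc1 | intermediate
12 | [2,4,6-tris(benzyloxy)-1,3-phenylene]bis{[2,4,6-tris(benzyloxy)-3-methylphenyl]methanol}, mixture of carbinol diastereomers | Cc1c(OCc2ccccc2)cc(OCc2ccccc2)c(C(O)c2c(OCc3ccccc3)cc(OCc3ccccc3)c(C(O)c3c(OCc4ccccc4)cc(OCc4ccccc4)c(C)c3OCc3ccccc3)c2OCc2ccccc2)c1OCc1ccccc1 | intermediate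
13 | 2,4-bis[(2,4,6-trihydroxy-3-methylphenyl)methyl]benzene-1,3,5-triol | Cc1c(O)cc(O)c(Cc2c(O)cc(O)c(Cc3c(O)cc(O)c(C)c3O)c2O)c1O | intermediate
14 | butyryl chloride | CCCC(Cl)=O | starting material
15 | 1-[3,5-bis[(3-butanoyl-2,4,6-trihydroxy-5-methylphenyl)methyl]-2,4,6-trihydroxyphenyl]butan-1-one (CNP0296563.0) | CCCC(=O)c1c(O)c(C)c(O)c(Cc2c(O)c(Cc3c(O)c(C)c(O)c(C(=O)CCC)c3O)c(O)c(C(=O)CCC)c2O)c1O | target

**Step count**
Total steps: 8. Longest linear sequence: 6 (steps 1, 2, 3, 6, 7, 8).

**Steps most likely to fail**

Step 6. The second bromine–lithium exchange may stall, or one C–Li site may be protonated, so that only one aldehyde adds; benzylic deprotonation of a benzyl ether by the organolithium may also compete. Fallback: the two bonds are made in two separate monolithium stages. Setting out from 5, n-BuLi (1.0 equiv., THF, −78 °C) should give 2,4,6-tris(benzyloxy)-3-bromophenyllithium F1. Addition of 9 (1.0 equiv.) and work-up should give the isolable bromo carbinol [2,4,6-tris(benzyloxy)-3-bromophenyl][2,4,6-tris(benzyloxy)-3-methylphenyl]methanol F2. F2 with n-BuLi (2.1 equiv., the first equivalent taking the hydroxyl proton) should give the lithium alkoxide aryllithium F3, which adds a second molecule of 9 and comes back to the route at 12.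

Step 8. AlCl3 may cleave or scramble the methylene bridges of the electron-rich diarylmethane (retro-Friedel–Crafts), and acylation may stop short of three ketones or stay at oxygen. Fallback: the ketones are installed while the phenols are still benzylated. Setting out from 12, ionic deoxygenation (Et3SiH, CF3CO2H, CH2Cl2, −20 → 0 °C) should give 1,3,5-tris(benzyloxy)-2,4-bis{[2,4,6-tris(benzyloxy)-3-methylphenyl]methyl}benzene F4. Mixed-anhydride acylation (butyric acid, (CF3CO)2O, CH2Cl2, 0 °C → rt) at the one open position of each ring should give the nonabenzyl triketone F5. Hydrogenolysis (H2, Pd/C, EtOAc–MeOH) should then remove the nine benzyl groups without touching the hydrogen-bonded aryl ketones and comes back to the route at 15.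

Step 7. Loss of the hindered carbinol oxygens may be incomplete, transient quinone methides may be trapped by neighbouring phenol rings, or the phloroglucinol rings may be over-reduced during a long hydrogenation. Fallback: deoxygenation and debenzylation are separated. Setting out from 12, Et3SiH and CF3CO2H in CH2Cl2 should reduce the doubly stabilised diarylmethyl cations to give F4 with all benzyl ethers intact. A short hydrogenolysis of F4 (H2, Pd(OH)2/C, THF–MeOH) then comes back to the route at 13.

**Further compounds**
F1 | step 6 | 2,4,6-tris(benzyloxy)-3-bromophenyllithium | [Li]c1c(OCc2ccccc2)cc(OCc2ccccc2)c(Br)c1OCc1ccccc1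
F2 | step 6 | [2,4,6-tris(benzyloxy)-3-bromophenyl][2,4,6-tris(benzyloxy)-3-methylphenyl]methanol (racemic) | Cc1c(OCc2ccccc2)cc(OCc2ccccc2)c(C(O)c2c(OCc3ccccc3)cc(OCc3ccccc3)c(Br)c2OCc2ccccc2)c1OCc1ccccc1
F3 | step 6 | lithium alkoxide aryllithium from F2 | Cc1c(OCc2ccccc2)cc(OCc2ccccc2)c(C(O[Li])c2c(OCc3ccccc3)cc(OCc3ccccc3)c([Li])c2OCc2ccccc2)c1OCc1ccccc1
F4 | step 7 | 1,3,5-tris(benzyloxy)-2,4-bis{[2,4,6-tris(benzyloxy)-3-methylphenyl]methyl}benzene | Cc1c(OCc2ccccc2)cc(OCc2ccccc2)c(Cc2c(OCc3ccccc3)cc(OCc3ccccc3)c(Cc3c(OCc4ccccc4)cc(OCc4ccccc4)c(C)c3OCc3ccccc3)c2OCc2ccccc2)c1OCc1ccccc1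
F5 | step 8 | 1-[2,4,6-tris(benzyloxy)-3,5-bis{[2,4,6-tris(benzyloxy)-3-butanoyl-5-methylphenyl]methyl}phenyl]butan-1-one | CCCC(=O)c1c(OCc2ccccc2)c(C)c(OCc2ccccc2)c(Cc2c(OCc3ccccc3)c(Cc3c(OCc4ccccc4)c(C)c(OCc4ccccc4)c(C(=O)CCC)c3OCc3ccccc3)c(OCc3ccccc3)c(C(=O)CCC)c2OCc2ccccc2)c1OCc1ccccc1
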